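The numbers of this flask stand for no real mixture; no experiment stands behind them.

A ratio of two rates was what I wanted for this flask, where living ends and protic impurity compete for the free monomer.

    free monomer + initiator → living end + monomer in chains (k1 = 0.0061 M⁻¹ s⁻¹)
    free monomer + living end → monomer in chains + living end, rate k2*[living end]*[free monomer] (k2 = 0.065 M⁻¹ s⁻¹)
    living end + transfer agent → dead chain (k3 = 0.0025 M⁻¹ s⁻¹)
    monomer in chains → over-reaction product (k4 = 2.7 × 10⁻⁸ s⁻¹)
    protic impurity + free monomer → quenched substrate (k5 = 2.3 × 10⁻⁴ M⁻¹ s⁻¹)

free monomer 0.050 M; transfer agent 1.50 mM; protic impurity 0.0250 M; initiator 0.25 mM; time 10 d

- the average divides the monomer in chains by the number of chains begun, living and dead together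
- run time (flask): 10 d

- average number of monomer units in a chain (chains begun, living or dead) at 10 d
- part of the free monomer that has reacted at 10 d

Initiator faced free monomer with a life of 0.911 h, shorter than the 0.526 d I reckoned for free monomer once the chains had begun, so I took 0.25 mM of chains as begun at once. I then divided the rate of propagation by the rate of quenching; free monomer stands in both, so it cancelled and time dropped out. This left the split S, the propagation constant times the living ends over the quenching constant times the protic impurity, a selectivity factor, which with 0.25 mM of living ends and the protic impurity at 0.0250 M was 2.83. Holding S there and counting the whole charge of free monomer as reacted, I put a share 73.9% of it into chains, which gave an estimate of 148 units per chain.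

The weak link was holding S constant. Living ends die with a life of 3.09 d, while the impurity falls as it quenches. After one monomer life I reckoned S at 3.56, and I expected it to fall after that as the ends went on dying; with the two drifts pulling opposite ways, I kept 148 as an estimate. Counting the ends over their whole life and leaving the impurity out, I put the reacted part at 98.7%, and the impurity adds to that.

The forecast, which differed from my 148 units per chain, said 146 (135 to 156) and 99.9% (99.8% to >99.9%), on the grounds that “they live long enough for propagation and the impurity together to use up nearly all the monomer”.

The simulation gave 146 and 99.9%, so the forecast held.

The flask's split read 3.4 at 0.440 d and 0.33 at 10.0 d, and my first S of 2.83 lay below the first reading and above the second. The lower reading belonged to a flask with 0.0832% of its free monomer left at 10.0 d. The same flask stopped at 2.5 d had 95.9% reacted, so S gives 142 units per chain there; the computed value was 143.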